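Numbering (germacrane): ring C1–C10 with C1=C10 (C14 methyl on C10), C4=C5 (C15H2O on C4), C6–OH, C7, C8–O; lactone C8–O–C12(=O)–C11(=C13H2)–C7.
Cuts: (a) the O15 ester, made last; (b) the C4=C5 olefin, reopened to a C4–SO2–C5 bridge, so that the ten-membered carbocycle comes from an eleven-membered thiacycle S,S-dioxide by Ramberg–Bäcklund ring contraction; (c) the S–C5 bond (thiolate alkylation); (d) C6–C7 (Barbier union of chloroacetaldehyde with a 3-(bromomethyl)butenolide); (e) C7=C11 (ring-closing metathesis) and C1–C2 (B-alkyl Suzuki coupling).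
Feature that allows (b): C4 and C5 carry no stereocentre in the target and lie between the sp3 carbons C3 and C6, so sulfur can be placed between them, the larger ring closed by a soft S-alkylation and SO2 expelled; both C4 epimers of the sulfone give the same olefin (stereoconvergent).
Forward order: C7–C10/C1 chain (carboalumination) → C1–C2 coupling → butenolide ring → C6–C7 union → lactone masked as lactol methyl acetal → eleven-membered sulfide ring → sulfone → ten-membered ring by SO2 extrusion → lactone restored → O15 acylation → desilylation.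
Stereochemistry: C8 from (S)-epichlorohydrin; C7 and C6 from C8 in the Barbier step (attack anti to the C8 side chain, chair transition state); C1=C10 (E) from syn-carbometalation; C4=C5 (C3 and C6 cis) from the cis-fused episulfone on the medium ring; side-chain olefin (E) from a stabilised Wittig reagent.

Key step: step 15

Remark: atom numbers in the text are the germacrane numbers given above; the target is (6R,7S,8S).
Remark: the C4 carbinol unit is introduced racemic and the lactol acetal carbon C12 is formed unselectively, so compounds 10–13, 15, 16 and 18–28 are epimer mixtures at these centres, which become planar in steps 15 and 16.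

Step 1
Reactants: 1 (S)-2-(chloromethyl)oxirane; 2 ethynyltrimethylsilane
Product: 3 (S)-1-chloro-5-(trimethylsilyl)pent-4-yn-2-ol
Conditions: 2, nBuLi, THF, −78 °C; BF3·OEt2; then 1, −78 °C
Reagents that add atoms: none
Why: Alkynylation of a terminal epoxide by a lithium acetylide/BF3 pair takes place only at the unsubstituted epoxide carbon, so the C–Cl bond and the stereocentre (later C8) are untouched and the S configuration is carried over.

Step 2
Reactants: 3 (S)-1-chloro-5-(trimethylsilyl)pent-4-yn-2-ol
Product: 6 (S)-hex-1-en-5-yn-3-ol, via epoxide 4 (not isolated), via silyl enynol 5 (not isolated)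
Conditions: Me3S+ I− (4 equiv), nBuLi (3.8 equiv), THF, −20 °C to rt; then K2CO3 (cat.), MeOH, rt
Reagents that add atoms: trimethylsulfonium iodide, C[S+](C)C.[I-]
Why: The excess ylide closes the chlorohydrin to terminal epoxide 4, opens it at CH2 and the betaine loses Me2S to give the allylic alcohol (Corey–Chaykovsky-type one-carbon homologation of an epoxide) without touching the carbinol centre, and K2CO3/MeOH then cleaves the alkynyl–Si bond.

Step 3
Reactants: 6 (S)-hex-1-en-5-yn-3-ol
Product: 7 (3S,5E)-6-iodo-5-methylhexa-1,5-dien-3-ol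
Conditions: Me3Al (3 equiv), Cp2ZrCl2 (0.25 equiv), CH2Cl2, 0 °C to rt; then I2, THF, −30 °C; aq. K2CO3
Reagents that add atoms: trimethylaluminium, C[Al](C)C; iodine, II
Why: Zirconium-catalysed carboalumination (Negishi) adds methyl and aluminium syn across the terminal alkyne with aluminium at the terminus, and iodinolysis with retention gives the E-iodoalkene, which fixes the E geometry of the later C1=C10 bond.

Step 4
Reactants: 8 2-vinyloxirane (racemic); 9 (4-methoxyphenyl)methanol
Product: 10 1-[(4-methoxybenzyl)oxy]but-3-en-2-ol (racemic)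
Conditions: NaH (0.1 equiv), 9 (3 equiv, neat), 60 °C
Reagents that add atoms: none
Why: Base-catalysed SN2 opening of the vinyl epoxide by the benzylic alkoxide occurs at the unsubstituted epoxide carbon; the new carbinol (later C4) needs no control because it is erased in step 15.

Step 5
Reactants: 10 1-[(4-methoxybenzyl)oxy]but-3-en-2-ol
Product: 11 1-[(4-methoxybenzyl)oxy]but-3-en-2-yl pivalate (racemic)
Conditions: PivCl, pyridine, DMAP (cat.), CH2Cl2, 0 °C to rt
Reagents that add atoms: pivaloyl chloride, CC(C)(C)C(=O)Cl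
Why: DMAP-catalysed acylation of the secondary alcohol gives a pivalate that blocks O4 through the basic coupling and is removed reductively in step 11.

Step 6
Reactants: 11 1-[(4-methoxybenzyl)oxy]but-3-en-2-yl pivalate; 7 (3S,5E)-6-iodo-5-methylhexa-1,5-dien-3-ol
Product: 13 (2RS,5E,8S)-8-hydroxy-1-[(4-methoxybenzyl)oxy]-6-methyldeca-5,9-dien-2-yl pivalate, via alkylborane 12 (not isolated)
Conditions: 11, 9-BBN, THF, 0 °C to rt; then 7, Pd(dppf)Cl2 (5 mol%), AsPh3, Cs2CO3, DMF/THF/H2O, rt
Reagents that add atoms: none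
Why: B-alkyl Suzuki–Miyaura coupling: anti-Markovnikov hydroboration gives primary borane 12, which couples with the iodoalkene with retention of the E geometry, and the free allylic alcohol is tolerated.

Step 7
Reactants: 13 (2RS,5E,8S)-8-hydroxy-1-[(4-methoxybenzyl)oxy]-6-methyldeca-5,9-dien-2-yl pivalate; 14 2-(bromomethyl)acrylic acid
Product: 15 (2RS,5E,8S)-1-[(4-methoxybenzyl)oxy]-6-methyl-2-(pivaloyloxy)deca-5,9-dien-8-yl 2-(bromomethyl)acrylate
Conditions: DCC, DMAP (5 mol%), CH2Cl2, −20 to 0 °C
Reagents that add atoms: none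
Why: Steglich esterification of the only free hydroxyl; low temperature and little DMAP keep the allylic bromide intact.

Step 8
Reactants: 15 (2RS,5E,8S)-1-[(4-methoxybenzyl)oxy]-6-methyl-2-(pivaloyloxy)deca-5,9-dien-8-yl 2-(bromomethyl)acrylate
Product: 16 (5S)-3-(bromomethyl)-5-[(2E)-7-[(4-methoxybenzyl)oxy]-2-methyl-6-(pivaloyloxy)hept-2-en-1-yl]furan-2(5H)-one
Conditions: second-generation Hoveyda–Grubbs catalyst RuCl2(SIMes)(=CH-C6H4-2-OiPr) (5 mol%), toluene (5 mM), 80 °C
Reagents that add atoms: none
Why: Ring-closing metathesis of the acrylate with the vinyl group closes the five-membered butenolide with loss of ethene, while the hindered trisubstituted C10=C1 alkene could only give a strained or larger ring and stays out.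

Step 9
Reactants: 16 (5S)-3-(bromomethyl)-5-[(2E)-7-[(4-methoxybenzyl)oxy]-2-methyl-6-(pivaloyloxy)hept-2-en-1-yl]furan-2(5H)-one; 17 chloroacetaldehyde
Product: 18 (4S,5S)-4-[(1S)-2-chloro-1-hydroxyethyl]-3-methylene-5-[(2E)-7-[(4-methoxybenzyl)oxy]-2-methyl-6-(pivaloyloxy)hept-2-en-1-yl]dihydrofuran-2(3H)-one
Conditions: In (powder, 1.5 equiv), 17 (50% in H2O, 3 equiv), THF/H2O 1:1, rt
Reagents that add atoms: none
Why: Barbier allylation through an allylindium reagent: the 2-(oxycarbonyl)allyl unit reacts at its ring terminus C7 with allylic transposition on the face anti to the C8 side chain, which sets C7 trans to C8, and through a Zimmerman–Traxler chair with the chloromethyl group equatorial, which sets the C6 carbinol in the 6,7-relationship of the target, the exocyclic methylene of the lactone appearing at the same time.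

Step 10
Reactants: 18 the chlorohydrin lactone of step 9
Product: 19 O6-tert-butyldimethylsilyl ether of 18
Conditions: TBSOTf, 2,6-lutidine, CH2Cl2, −78 °C
Reagents that add atoms: tert-butyldimethylsilyl trifluoromethanesulfonate, CC(C)(C)[Si](C)(C)OS(=O)(=O)C(F)(F)F
Why: Silylation of the secondary alcohol under non-basic conditions avoids both epoxide closure of the chlorohydrin and migration of the lactone to O6.

Step 11
Reactants: 19 O6-tert-butyldimethylsilyl ether of 18
Product: 21 C12 methyl acetal (2-methoxy-3-methylenetetrahydrofuran) bearing free O4–H and the O6 silyl ether and the C5 chloride, via lactol 20 (not isolated)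
Conditions: iBu2AlH (4.5 equiv), CH2Cl2, −78 °C; aq. KNaC4H4O6; then MeOH, PPTS (cat.), rt
Reagents that add atoms: methanol, CO
Why: 1,2-Reduction of the lactone at −78 °C stops at the lactol aluminate while the pivalate is cleaved reductively, and acid-catalysed acetalisation in methanol then masks the lactol as a base-stable acetal that is neither a Michael acceptor nor an enolisable ester (both C12 anomers serve).

Step 12
Reactants: 21 the C12 methyl acetal alcohol of step 11
Product: 22 C4 thioacetate of 21
Conditions: AcSH, PPh3, DIAD, THF, 0 °C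
Reagents that add atoms: thioacetic acid, CC(=O)S
Why: Mitsunobu substitution of the secondary alcohol by thioacetic acid (SN2 with inversion at C4, which is irrelevant because both epimers are carried on).

Step 13
Reactants: 22 C4 thioacetate of 21
Product: 23 eleven-membered cyclic sulfide (S between C4 and C5; ring S–C5–C6–C7–C8–C9–C10=C1–C2–C3–C4) fused at C7–C8 to the methoxy-methylene-tetrahydrofuran
Conditions: Cs2CO3, NaI (cat.), MeOH/DMF 1:9 (1 mM, degassed), 50 °C, slow addition
Reagents that add atoms: none
Why: Methanolysis frees the caesium thiolate, which closes the eleven-membered ring by intramolecular SN2 at the primary C5 (iodide-assisted chloride displacement) under high dilution, soft thiolate alkylation being among the most reliable macrocyclisations.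

Step 14
Reactants: 23 the eleven-membered cyclic sulfide
Product: 24 the corresponding cyclic sulfone (thiacycloundecene S,S-dioxide)
Conditions: H2O2 (30% aq.), (NH4)6Mo7O24·4H2O (10 mol%), MeOH, 0 °C to rt
Reagents that add atoms: hydrogen peroxide, OO
Why: Molybdate-catalysed peroxide oxidation takes the sulfide to the sulfone and leaves the isolated alkenes, the acetal and the ethers untouched.

Step 15
Reactants: 24 the eleven-membered cyclic sulfone
Product: 27 cyclodeca-1(10),4-diene (C1=C10 E; C3 and C6 cis on C4=C5) carrying the C15 PMB ether, the O6 TBS ether and the C12 methyl acetal, via bromo sulfone 25 (not isolated), via episulfone 26 (not isolated)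
Conditions: CBr2F2, KOH/Al2O3, tBuOH/CH2Cl2, 0 °C to rt
Reagents that add atoms: none
Why: Ramberg–Bäcklund reaction with halogenation in the flask: KOH on alumina deprotonates the sulfone at C5 (or C4), CBr2F2 brominates the carbanion to 25, the second α-carbanion displaces bromide in a 1,3-elimination (3-exo-tet) to the thiirane dioxide 26, and cheletropic loss of SO2 leaves the C4=C5 double bond, so the eleven-membered thiacycle contracts to the ten-membered carbocycle. The closest known reaction type is the Ramberg–Bäcklund ring contraction of macrocyclic sulfones to medium-ring cycloalkenes, including trisubstituted ones. No stereocentre is created; the olefin geometry is fixed at the episulfone, which on a ten-membered ring should be cis-fused, so C3 and C6 end up cis on the double bond as in the target (E by CIP because of the C15 oxygen). Both C4 epimers and both bromide epimers funnel into the same olefin because C4 and C5 become planar. The step needs 1,3-displacement to beat β-loss of the C15 or C6 alkoxide from the sulfonyl carbanions; the PMB and silyl ethers are poor leaving groups, the intramolecular displacement is fast, and the acetal-masked lactol offers no enolisable or electrophilic site.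

Step 16
Reactants: 27 the cyclodecadiene methyl acetal
Product: 29 8,12-lactone (α-methylene γ-lactone) with O6 TBS and O15 PMB, via lactol 28 (not isolated)
Conditions: PPTS, acetone/H2O 4:1, 40 °C; then MnO2 (excess), CH2Cl2, rt
Reagents that add atoms: water, O
Why: Mild acid hydrolysis of the allylic methyl acetal gives lactol 28, whose allylic hemiacetal is oxidised by MnO2 to the α-methylene γ-lactone, while the silyl and PMB ethers survive both operations.

Step 17
Reactants: 29 the O6-TBS O15-PMB lactone
Product: 30 C15 primary allylic alcohol (O6 TBS lactone)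
Conditions: DDQ, CH2Cl2/pH 7 buffer 10:1, 0 °C
Reagents that add atoms: none
Why: Oxidative cleavage of the p-methoxybenzyl ether by DDQ (hydride abstraction, then hydrolysis of the oxocarbenium ion) frees only O15.

Step 18
Reactants: 31 2-[(tert-butyldimethylsilyl)oxy]acetaldehyde; 32 ethyl 2-(triphenyl-λ5-phosphanylidene)propanoate
Product: 33 ethyl (E)-4-[(tert-butyldimethylsilyl)oxy]-2-methylbut-2-enoate
Conditions: CH2Cl2, rt
Reagents that add atoms: none
Why: Wittig reaction of a stabilised ylide gives the E trisubstituted enoate (ester trans to the CH2O group).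

Step 19
Reactants: 33 ethyl (E)-4-[(tert-butyldimethylsilyl)oxy]-2-methylbut-2-enoate
Product: 34 (E)-4-[(tert-butyldimethylsilyl)oxy]-2-methylbut-2-enoic acid
Conditions: LiOH, THF/H2O 3:1, rt; then 1 M HCl to pH 4
Reagents that add atoms: lithium hydroxide, [Li+].[OH-]
Why: Saponification of the ethyl ester; the primary silyl ether withstands LiOH and brief mild acidification.

Step 20
Reactants: 30 the C15 alcohol; 34 (E)-4-[(tert-butyldimethylsilyl)oxy]-2-methylbut-2-enoic acid
Product: 35 bis-TBS ether of the target (O6 and side-chain O silylated)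
Conditions: EDC·HCl, DMAP (cat.), CH2Cl2, 0 °C to rt
Reagents that add atoms: none
Why: Carbodiimide/DMAP esterification of the primary allylic O15 with acid 34; O6 is silylated and cannot compete.

Step 21
Reactants: 35 bis-TBS ether of the target
Product: 36 the target (6R,7S,8S; CNP0326626.2)
Conditions: HF·pyridine, pyridine, THF, 0 °C to rt
Reagents that add atoms: none
Why: Fluoride cleavage of both silyl ethers under buffered, weakly acidic conditions leaves the α-methylene lactone and the two esters intact and touches no stereocentre.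

Compound list
1 | (S)-2-(chloromethyl)oxirane | ClC[C@@H]1CO1 | starting material
2 | ethynyltrimethylsilane | C#C[Si](C)(C)C | starting material
3 | (S)-1-chloro-5-(trimethylsilyl)pent-4-yn-2-ol | ClC[C@@H](O)CC#C[Si](C)(C)C | intermediate
4 | (S)-trimethyl[3-(oxiran-2-yl)prop-1-yn-1-yl]silane (not isolated) | C1[C@@H](O1)CC#C[Si](C)(C)C | intermediate
5 | (S)-6-(trimethylsilyl)hex-1-en-5-yn-3-ol (not isolated) | C=C[C@@H](O)CC#C[Si](C)(C)C | intermediate
6 | (S)-hex-1-en-5-yn-3-ol | C=C[C@@H](O)CC#C | intermediate
7 | (3S,5E)-6-iodo-5-methylhexa-1,5-dien-3-ol | C=C[C@@H](O)C/C(C)=C/I | intermediate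
8 | 2-vinyloxirane (racemic) | C=CC1CO1 | starting material
9 | (4-methoxyphenyl)methanol | COc1ccc(CO)cc1 | starting material
10 | 1-[(4-methoxybenzyl)oxy]but-3-en-2-ol (racemic) | C=CC(O)COCc1ccc(OC)cc1 | intermediate
11 | 1-[(4-methoxybenzyl)oxy]but-3-en-2-yl pivalate (racemic) | C=CC(OC(=O)C(C)(C)C)COCc1ccc(OC)cc1 | intermediate
12 | 4-(9-borabicyclo[3.3.1]nonan-9-yl)-1-[(4-methoxybenzyl)oxy]butan-2-yl pivalate (not isolated) | CC(C)(C)C(=O)OC(CCB1C2CCCC1CCC2)COCc1ccc(OC)cc1 | intermediate
13 | (2RS,5E,8S)-8-hydroxy-1-[(4-methoxybenzyl)oxy]-6-methyldeca-5,9-dien-2-yl pivalate | C=C[C@@H](O)C/C(C)=C/CCC(OC(=O)C(C)(C)C)COCc1ccc(OC)cc1 | intermediate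
14 | 2-(bromomethyl)acrylic acid | C=C(CBr)C(=O)O | starting material
15 | (2RS,5E,8S)-1-[(4-methoxybenzyl)oxy]-6-methyl-2-(pivaloyloxy)deca-5,9-dien-8-yl 2-(bromomethyl)acrylate | C=C[C@@H](OC(=O)C(=C)CBr)C/C(C)=C/CCC(OC(=O)C(C)(C)C)COCc1ccc(OC)cc1 | intermediate
16 | (5S)-3-(bromomethyl)-5-[(2E)-7-[(4-methoxybenzyl)oxy]-2-methyl-6-(pivaloyloxy)hept-2-en-1-yl]furan-2(5H)-one | O=C1O[C@@H](C/C(C)=C/CCC(OC(=O)C(C)(C)C)COCc2ccc(OC)cc2)C=C1CBr | intermediate
17 | chloroacetaldehyde | O=CCCl | starting material
18 | (4S,5S)-4-[(1S)-2-chloro-1-hydroxyethyl]-3-methylene-5-[(2E)-7-[(4-methoxybenzyl)oxy]-2-methyl-6-(pivaloyloxy)hept-2-en-1-yl]dihydrofuran-2(3H)-one | C=C1C(=O)O[C@@H](C/C(C)=C/CCC(OC(=O)C(C)(C)C)COCc2ccc(OC)cc2)[C@@H]1[C@H](O)CCl | intermediate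
19 | O6-tert-butyldimethylsilyl ether of 18 (C6, C7, C8 as in 18) | C=C1C(=O)O[C@@H](C/C(C)=C/CCC(OC(=O)C(C)(C)C)COCc2ccc(OC)cc2)[C@@H]1[C@H](O[Si](C)(C)C(C)(C)C)CCl | intermediate
20 | lactol from 19 with the C4 pivalate cleaved (not isolated; C12 and C4 epimers) | C=C1C(O)O[C@@H](C/C(C)=C/CCC(O)COCc2ccc(OC)cc2)[C@@H]1[C@H](O[Si](C)(C)C(C)(C)C)CCl | intermediate
21 | C12 methyl acetal of 20: 2-methoxy-3-methylenetetrahydrofuran with free C4 hydroxyl, O6 silyl ether, C5 chloride (C6, C7, C8 as in 18) | C=C1C(OC)O[C@@H](C/C(C)=C/CCC(O)COCc2ccc(OC)cc2)[C@@H]1[C@H](O[Si](C)(C)C(C)(C)C)CCl | intermediate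
22 | C4 S-acetyl thiol (thioacetate) of 21 | C=C1C(OC)O[C@@H](C/C(C)=C/CCC(SC(C)=O)COCc2ccc(OC)cc2)[C@@H]1[C@H](O[Si](C)(C)C(C)(C)C)CCl | intermediate
23 | eleven-membered cyclic sulfide, S between C4 and C5, E olefin C1=C10, fused at C7–C8 to the 2-methoxy-3-methylenetetrahydrofuran (C6, C7, C8 as in the target) | C=C1C(OC)O[C@H]2C/C(C)=C/CCC(COCc3ccc(OC)cc3)SC[C@@H](O[Si](C)(C)C(C)(C)C)[C@H]12 | intermediate
24 | S,S-dioxide of 23 | C=C1C(OC)O[C@H]2C/C(C)=C/CCC(COCc3ccc(OC)cc3)S(=O)(=O)C[C@@H](O[Si](C)(C)C(C)(C)C)[C@H]12 | intermediate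
25 | α-bromo sulfone from 24 (not isolated; Br drawn at C5, the C4 bromide would give the same episulfone) | C=C1C(OC)O[C@H]2C/C(C)=C/CCC(COCc3ccc(OC)cc3)S(=O)(=O)C(Br)[C@@H](O[Si](C)(C)C(C)(C)C)[C@H]12 | intermediate
26 | episulfone (thiirane 1,1-dioxide across C4–C5) on the ten-membered ring (not isolated) | C=C1C(OC)O[C@H]2C/C(C)=C/CCC3(COCc4ccc(OC)cc4)S(=O)(=O)C3[C@@H](O[Si](C)(C)C(C)(C)C)[C@H]12 | intermediate
27 | cyclodeca-1(10),4-diene with C12 methyl acetal, O15 PMB ether, O6 TBS ether (C1=C10 E; C3 and C6 cis on C4=C5; C6, C7, C8 as in the target) | C=C1C(OC)O[C@H]2C/C(C)=C/CC/C(COCc3ccc(OC)cc3)=C\[C@@H](O[Si](C)(C)C(C)(C)C)[C@H]12 | intermediate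
28 | lactol from 27 (not isolated) | C=C1C(O)O[C@H]2C/C(C)=C/CC/C(COCc3ccc(OC)cc3)=C\[C@@H](O[Si](C)(C)C(C)(C)C)[C@H]12 | intermediate
29 | 8,12-lactone with O15 PMB ether and O6 TBS ether | C=C1C(=O)O[C@H]2C/C(C)=C/CC/C(COCc3ccc(OC)cc3)=C\[C@@H](O[Si](C)(C)C(C)(C)C)[C@H]12 | intermediate
30 | 8,12-lactone with free C15 hydroxyl and O6 TBS ether | C=C1C(=O)O[C@H]2C/C(C)=C/CC/C(CO)=C\[C@@H](O[Si](C)(C)C(C)(C)C)[C@H]12 | intermediate
31 | 2-[(tert-butyldimethylsilyl)oxy]acetaldehyde | O=CCO[Si](C)(C)C(C)(C)C | starting material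
32 | ethyl 2-(triphenyl-λ5-phosphanylidene)propanoate | CCOC(=O)C(C)=P(c1ccccc1)(c1ccccc1)c1ccccc1 | starting material
33 | ethyl (E)-4-[(tert-butyldimethylsilyl)oxy]-2-methylbut-2-enoate | CCOC(=O)/C(C)=C/CO[Si](C)(C)C(C)(C)C | intermediate
34 | (E)-4-[(tert-butyldimethylsilyl)oxy]-2-methylbut-2-enoic acid | OC(=O)/C(C)=C/CO[Si](C)(C)C(C)(C)C | intermediate
35 | bis-TBS ether of the target (O6 and side-chain oxygen) | C=C1C(=O)O[C@H]2C/C(C)=C/CC/C(COC(=O)/C(C)=C/CO[Si](C)(C)C(C)(C)C)=C\[C@@H](O[Si](C)(C)C(C)(C)C)[C@H]12 | intermediate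
36 | target: (6R,7S,8S)-6-hydroxy-15-[(E)-4-hydroxy-2-methylbut-2-enoyloxy]germacra-1(10)E,4,11(13)-trien-12,8-olide (C3 and C6 cis on C4=C5) | C=C1C(=O)O[C@H]2C/C(C)=C/CC/C(COC(=O)/C(C)=C/CO)=C\[C@@H](O)[C@H]12 | target

Total step count: 21
Longest linear sequence: 17 steps (steps 1–3, 6–17, 20, 21); steps 4–5 and 18–19 are side branches.

Steps most likely to fail

Step 15. The sulfonyl carbanions may lose the C15 or C6 alkoxide (β-elimination) or be brominated twice before the 1,3-displacement, and part of the material may extrude to the ring-trans olefin. The fallback closes the C4=C5 bond directly, without extrusion. It sets out from 21: displacement of the chloride by 1-phenyl-1H-tetrazole-5-thiol (K2CO3, NaI, DMF) should give the tetrazolyl sulfide F1, oxidation (H2O2, (NH4)6Mo7O24·4H2O) the tetrazolyl sulfone F2, and Dess–Martin oxidation of the C4 alcohol the keto sulfone F3; KN(SiMe3)2 in THF at −78 °C under high dilution should then close the ten-membered ring by an intramolecular Julia–Kocienski olefination and return to the route at 27.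

Step 13. SN2 at the β-silyloxy primary chloride may be slow, so that intermolecular S-alkylation and disulfide formation take over. The fallback closes the sulfur ring by epoxide opening. It sets out from 21: Bu4NF removes the silyl group and the alkoxide closes the C5–C6 epoxide to give the epoxy alcohol F4; Mitsunobu reaction with thioacetic acid gives the epoxy thioacetate F5; Cs2CO3 in MeOH/DMF under high dilution frees the thiolate, which should open the terminal epoxide at C5 to the hydroxy thiacycle F6; silylation (TBSOTf, 2,6-lutidine) returns to the route at 23.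

Step 8. The allylic bromide may decompose the ruthenium carbene and closure onto the 1,1-disubstituted acrylate may be slow, so that dimerisation competes. The fallback introduces C13 after the ring is closed. It sets out from 13: acryloyl chloride and iPr2NEt give the acrylate F7, ring-closing metathesis with the same catalyst gives the C11-unsubstituted butenolide F8, Morita–Baylis–Hillman hydroxymethylation (aqueous formaldehyde, imidazole, THF) gives the hydroxymethyl butenolide F9, and CBr4/PPh3 returns to the route at 16.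

Further compounds
F1 | step 15 | tetrazolyl sulfide: 21 with the C5 chloride replaced by (1-phenyl-1H-tetrazol-5-yl)sulfanyl | C=C1C(OC)O[C@@H](C/C(C)=C/CCC(O)COCc2ccc(OC)cc2)[C@@H]1[C@H](O[Si](C)(C)C(C)(C)C)CSC1=NN=NN1c1ccccc1
F2 | step 15 | tetrazolyl sulfone: S,S-dioxide of F1 | C=C1C(OC)O[C@@H](C/C(C)=C/CCC(O)COCc2ccc(OC)cc2)[C@@H]1[C@H](O[Si](C)(C)C(C)(C)C)CS(=O)(=O)C1=NN=NN1c1ccccc1
F3 | step 15 | keto sulfone: F2 with the C4 carbinol oxidised to the ketone | C=C1C(OC)O[C@@H](C/C(C)=C/CCC(=O)COCc2ccc(OC)cc2)[C@@H]1[C@H](O[Si](C)(C)C(C)(C)C)CS(=O)(=O)C1=NN=NN1c1ccccc1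
F4 | step 13 | epoxy alcohol: C5–C6 epoxide from 21 with free C4 hydroxyl | C=C1C(OC)O[C@@H](C/C(C)=C/CCC(O)COCc2ccc(OC)cc2)[C@@H]1[C@H]1CO1
F5 | step 13 | epoxy thioacetate: C4 thioacetate of F4 | C=C1C(OC)O[C@@H](C/C(C)=C/CCC(SC(C)=O)COCc2ccc(OC)cc2)[C@@H]1[C@H]1CO1
F6 | step 13 | hydroxy thiacycle: 23 with free C6 hydroxyl | C=C1C(OC)O[C@H]2C/C(C)=C/CCC(COCc3ccc(OC)cc3)SC[C@@H](O)[C@H]12
F7 | step 8 | acrylate of 13 | C=C[C@@H](OC(=O)C=C)C/C(C)=C/CCC(OC(=O)C(C)(C)C)COCc1ccc(OC)cc1
F8 | step 8 | (5S)-5-substituted furan-2(5H)-one without the C13 carbon | O=C1O[C@@H](C/C(C)=C/CCC(OC(=O)C(C)(C)C)COCc2ccc(OC)cc2)C=C1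
F9 | step 8 | (5S)-3-(hydroxymethyl)-5-substituted furan-2(5H)-one | O=C1O[C@@H](C/C(C)=C/CCC(OC(=O)C(C)(C)C)COCc2ccc(OC)cc2)C=C1CO
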